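**Strategy.** Everything rests on cutting the axial C6–CH3 bond of the 1,2-dioxane ring (O1–O2–C3–C4–C5–C6). Without that methyl, C6 is a ketone-level carbon flanked by two homochiral arms, C5–C4(CH3) and C1′–C2′(CH3). The C3–C3′ backbone is therefore C2-symmetric, and one double auxiliary alkylation sets C4 and C2′ together. The key step ionises a 3,6-dimethoxy-1,2-dioxane, used as its full C3/C6 isomer mixture, at C6 and transfers methyl axially, trans to the equatorial C4–CH3. This is a stereoconvergent construction of the peroxide-bearing quaternary centre. Its precursor comes in one operation from an alkenal by ozonolysis in methanol. The same axial rule then installs the C3 acetate chain.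

Key step: step 8

Assumption: compounds 1, 3, 9 and 19 are taken as catalogue chemicals; the locants O1–O2–C3–C4–C5–C6 (ring) and C1′–C11′ (side chain) are used throughout, also for open-chain precursors.

**Step 1**
Reactants: 1 3-chloro-2-(chloromethyl)prop-1-ene
Product: 2 3-iodo-2-(iodomethyl)prop-1-ene
Conditions: NaI (2.5 equiv), acetone, rt, dark
Reagents that add atoms: sodium iodide [Na+].[I-]
Why: Finkelstein reaction: SN2 halide exchange at the two unhindered allylic carbons is driven by precipitation of the chloride salt from acetone and gives the more reactive bis-electrophile, with no stereocentre involved.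

**Step 2**
Reactants: 2 3-iodo-2-(iodomethyl)prop-1-ene; 3 (4R)-4-benzyl-3-propanoyl-1,3-oxazolidin-2-one (2.2 equiv)
Product: 6 (4R,4′R)-3,3′-[(2S,6S)-2,6-dimethyl-4-methylideneheptanedioyl]bis(4-benzyl-1,3-oxazolidin-2-one), via sodium (Z)-enolate 4 (not isolated), via monoalkylated allylic iodide 5 (not isolated)
Conditions: NaHMDS (2.2 equiv), THF, −78 °C; then 2 (1.0 equiv), −78 → −20 °C
Reagents that add atoms: none
Why: Two-directional Evans asymmetric alkylation: the chelated (Z)-enolate 4 is shielded on one face by the benzyl group of the (R)-auxiliary, so each allylic carbon of 2 and then of 5 (SN2 and SN2′ give the same skeleton) is taken from the open face, which sets C4 and C2′ both as (S) in 6, and running the same selective event twice moves the minor series into a separable diastereomer.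

**Step 3**
Reactants: 6 bis-imide
Product: 7 (2S,6S)-2,6-dimethyl-4-methylideneheptane-1,7-diol
Conditions: LiBH4 (5 equiv), MeOH (5 equiv), Et2O, 0 °C
Reagents that add atoms: none
Why: Reductive cleavage of N-acyloxazolidinones with lithium borohydride attacks only the exocyclic imide carbonyls, leaves the isolated alkene and the α-stereocentres untouched, and should give the C2-symmetric diol.

**Step 4**
Reactants: 7 (2S,6S)-2,6-dimethyl-4-methylideneheptane-1,7-diol
Product: 8 (2S,6S)-7-hydroxy-2,6-dimethyl-4-methylideneheptyl 4-methylbenzenesulfonate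
Conditions: TsCl (1.05 equiv), Ag2O (1.5 equiv), KI (0.2 equiv), CH2Cl2, 0 °C → rt
Reagents that add atoms: 4-toluenesulfonyl chloride Cc1ccc(cc1)S(=O)(=O)Cl
Why: Silver(I) oxide-mediated monotosylation of a symmetrical diol: the two hydroxyl groups of C2-symmetric 7 are homotopic, so the first sulfonylation gives one compound whichever end reacts, and limiting TsCl holds back the second.

**Step 5**
Reactants: 8 monotosylate; 9 (8-bromooctyl)benzene (3 equiv)
Product: 11 (2S,6R)-2,6-dimethyl-4-methylidene-15-phenylpentadecan-1-ol, via 8-phenyloctylmagnesium bromide 10 (not isolated)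
Conditions: 9, Mg, THF, 40 °C; then 8, Li2CuCl4 (5 mol %), THF, −30 °C → rt
Reagents that add atoms: none
Why: Copper-catalysed Grignard–tosylate cross-coupling (Kochi type): after one equivalent of 10 has deprotonated the hydroxyl group, the alkylcuprate displaces the primary tosylate at C3′ next to, but not at, C2′, so the stereocentre is untouched and only its descriptor changes from S to R through the CIP ranking.

**Step 6**
Reactants: 11 alkenol
Product: 12 (2S,6R)-2,6-dimethyl-4-methylidene-15-phenylpentadecanal
Conditions: TEMPO (10 mol %), PhI(OAc)2 (1.1 equiv), CH2Cl2, rt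
Reagents that add atoms: none
Why: TEMPO/PhI(OAc)2 (oxoammonium) oxidation stops at the aldehyde, is mild enough not to epimerise C4 and ignores the 1,1-disubstituted alkene.

**Step 7**
Reactants: 12 alkenal
Product: 16 (4S)-3,6-dimethoxy-4-methyl-6-[(2R)-2-methyl-11-phenylundecyl]-1,2-dioxane as C3/C6 isomer mixture, via carbonyl oxide 13 (not isolated), via methoxy hydroperoxide 14 (not isolated), via peroxyhemiacetal 15 (not isolated)
Conditions: O3, CH2Cl2–MeOH 1:1, −78 °C; N2 purge; then p-TsOH·H2O (5 mol %), 0 °C
Reagents that add atoms: ozone [O-][O+]=O; methanol CO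
Why: Criegee ozonolysis in a participating solvent: the 1,1-disubstituted alkene fragments to the more substituted carbonyl oxide 13, methanol traps it as α-methoxy hydroperoxide 14, its OOH group adds 6-exo-trig to the C3 aldehyde to give 15, and acid-catalysed acetal exchange caps C3, the configurations at C3 and C6 being irrelevant because both centres are ionised later.

**Step 8**
Reactants: 16 3,6-dimethoxy-1,2-dioxane (isomer mixture)
Product: 18 (4S,6R)-3-methoxy-4,6-dimethyl-6-[(2R)-2-methyl-11-phenylundecyl]-1,2-dioxane as both C3 anomers, via C6 peroxycarbenium aluminate 17 (not isolated)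
Conditions: Me3Al (2.0 equiv, hexanes), CH2Cl2, −78 → −30 °C; aq. Rochelle salt
Reagents that add atoms: trimethylaluminium C[Al](C)C
Why: Proposed new method: Me3Al binds the methoxy oxygen at the ketal carbon C6, which is more basic than the peroxide oxygens, and ionises it to the tertiary peroxycarbenium ion pair 17 (C6=O1+), within which the methoxytrimethylaluminate hands one methyl group to C6. The closest known reaction types are the Lewis acid-mediated substitution of 3-alkoxy-1,2-dioxanes and 3-alkoxy-1,2-dioxolanes by allylsilanes and silyl ketene acetals through peroxycarbenium ions, and the axial C-methylation of cyclic ketals and lactol derivatives with Me3Al, which trioxane-type endoperoxides are known to survive; what is new is a σ-bonded methyl donor on a peroxycarbenium ion. The step closes no ring, and the 1,2-dioxane made in step 7 should stay closed because the Lewis acid prefers the exocyclic methoxy oxygen to the less basic ring oxygen O1. The only new stereocentre, C6, is set by the stereoelectronic preference for axial attack on the half-chair that carries C4–CH3 pseudoequatorially, so methyl enters trans to C4–CH3 and the C1′ chain ends up equatorial, which is the (6R) configuration. The step is stereoconvergent: all C3/C6 isomers of 16 give the same planar C6 cation, and both C3 anomers react through the C4-equatorial half-chair because axial attack on the flipped form would be syn-diaxial to C4–CH3. It needs site selectivity for C6 over C3, secured by the much easier ionisation of a ketal than of an acetal at low temperature with limited reagent, and chemoselectivity for C–O over O–O cleavage, secured by the low temperature and the hindered, weakly basic dialkyl peroxide.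

**Step 9**
Reactants: 18 3-methoxy-1,2-dioxane; 19 tert-butyl[(1-methoxyethenyl)oxy]dimethylsilane (3 equiv)
Product: 21 methyl 2-[(3S,4S,6R)-4,6-dimethyl-6-[(2R)-2-methyl-11-phenylundecyl]-1,2-dioxan-3-yl]acetate, via C3 peroxycarbenium triflate 20 (not isolated)
Conditions: TMSOTf (0.2 equiv), CH2Cl2, −78 °C
Reagents that add atoms: none
Why: Mukaiyama-type peroxycarbenium substitution, a known reaction of 3-alkoxy-1,2-dioxanes and -dioxolanes with silyl ketene acetals: TMSOTf ionises C3–OMe to 20, whose half-chair is locked by the cis-1,3 pair C4–CH3/C6–C1′ (both equatorial), and axial attack of 19 on the face away from the axial C6–CH3 sets C3 as (S) with the acetate chain cis to C4–CH3.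

**Step 10**
Reactants: 21 methyl ester
Product: 22 2-[(3S,4S,6R)-4,6-dimethyl-6-[(2R)-2-methyl-11-phenylundecyl]-1,2-dioxan-3-yl]acetic acid (target)
Conditions: LiOH (3 equiv), THF–H2O 3:1, 0 °C; then 1 M HCl to pH 3
Reagents that add atoms: lithium hydroxide [Li+].[OH-]
Why: Ester saponification, which dialkyl peroxides tolerate; short contact at 0 °C should keep the β-peroxy ester from E1cB ring opening, so C3 is not scrambled.

**Compound list**
1 | 3-chloro-2-(chloromethyl)prop-1-ene | C=C(CCl)CCl | starting material
2 | 3-iodo-2-(iodomethyl)prop-1-ene | C=C(CI)CI | intermediate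
3 | (4R)-4-benzyl-3-propanoyl-1,3-oxazolidin-2-one | CCC(=O)N1[C@H](Cc2ccccc2)COC1=O | starting material
4 | sodium (Z)-enolate of 3 | C/C=C(\[O-])N1[C@H](Cc2ccccc2)COC1=O.[Na+] | intermediate
5 | (4R)-4-benzyl-3-[(2S)-4-(iodomethyl)-2-methylpent-4-enoyl]-1,3-oxazolidin-2-one | C=C(CI)C[C@H](C)C(=O)N1[C@H](Cc2ccccc2)COC1=O | intermediate
6 | (4R,4′R)-3,3′-[(2S,6S)-2,6-dimethyl-4-methylideneheptanedioyl]bis(4-benzyl-1,3-oxazolidin-2-one) | C=C(C[C@H](C)C(=O)N1[C@H](Cc2ccccc2)COC1=O)C[C@H](C)C(=O)N1[C@H](Cc2ccccc2)COC1=O | intermediate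
7 | (2S,6S)-2,6-dimethyl-4-methylideneheptane-1,7-diol | C=C(C[C@H](C)CO)C[C@H](C)CO | intermediate
8 | (2S,6S)-7-hydroxy-2,6-dimethyl-4-methylideneheptyl 4-methylbenzenesulfonate | C=C(C[C@H](C)CO)C[C@H](C)COS(=O)(=O)c1ccc(C)cc1 | intermediate
9 | (8-bromooctyl)benzene | BrCCCCCCCCc1ccccc1 | starting material
10 | 8-phenyloctylmagnesium bromide | Br[Mg]CCCCCCCCc1ccccc1 | intermediate
11 | (2S,6R)-2,6-dimethyl-4-methylidene-15-phenylpentadecan-1-ol | C=C(C[C@H](C)CO)C[C@H](C)CCCCCCCCCc1ccccc1 | intermediate
12 | (2S,6R)-2,6-dimethyl-4-methylidene-15-phenylpentadecanal | C=C(C[C@H](C)C=O)C[C@H](C)CCCCCCCCCc1ccccc1 | intermediate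
13 | carbonyl oxide at C6 of (2S,6R)-2,6-dimethyl-4-oxo-15-phenylpentadecanal | [O-][O+]=C(C[C@H](C)C=O)C[C@H](C)CCCCCCCCCc1ccccc1 | intermediate
14 | (2S,6R)-4-hydroperoxy-4-methoxy-2,6-dimethyl-15-phenylpentadecanal (both epimers at the ketal carbon) | COC(OO)(C[C@H](C)C=O)C[C@H](C)CCCCCCCCCc1ccccc1 | intermediate
15 | (4S)-6-methoxy-4-methyl-6-[(2R)-2-methyl-11-phenylundecyl]-1,2-dioxan-3-ol (C3/C6 isomer mixture) | COC1(C[C@H](C)CCCCCCCCCc2ccccc2)C[C@H](C)C(O)OO1 | intermediate
16 | (4S)-3,6-dimethoxy-4-methyl-6-[(2R)-2-methyl-11-phenylundecyl]-1,2-dioxane (C3/C6 isomer mixture) | COC1(C[C@H](C)CCCCCCCCCc2ccccc2)C[C@H](C)C(OC)OO1 | intermediate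
17 | C6 peroxycarbenium ion (C6=O1+) paired with methoxytrimethylaluminate | C[C@H](CCCCCCCCCc1ccccc1)CC1C[C@H](C)C(OC)O[O+]=1.CO[Al-](C)(C)C | intermediate
18 | (4S,6R)-3-methoxy-4,6-dimethyl-6-[(2R)-2-methyl-11-phenylundecyl]-1,2-dioxane (both C3 anomers) | C[C@H](CCCCCCCCCc1ccccc1)C[C@]1(C)C[C@H](C)C(OC)OO1 | intermediate
19 | tert-butyl[(1-methoxyethenyl)oxy]dimethylsilane | C=C(OC)O[Si](C)(C)C(C)(C)C | starting material
20 | C3 peroxycarbenium ion (C3=O2+) paired with triflate | C[C@H](CCCCCCCCCc1ccccc1)C[C@]1(C)C[C@H](C)C=[O+]O1.[O-]S(=O)(=O)C(F)(F)F | intermediate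
21 | methyl 2-[(3S,4S,6R)-4,6-dimethyl-6-[(2R)-2-methyl-11-phenylundecyl]-1,2-dioxan-3-yl]acetate | C[C@H](CCCCCCCCCc1ccccc1)C[C@]1(C)C[C@H](C)[C@H](CC(=O)OC)OO1 | intermediate
22 | 2-[(3S,4S,6R)-4,6-dimethyl-6-[(2R)-2-methyl-11-phenylundecyl]-1,2-dioxan-3-yl]acetic acid | C[C@H](CCCCCCCCCc1ccccc1)C[C@]1(C)C[C@H](C)[C@H](CC(=O)O)OO1 | target

**Total steps:** 10. **Longest linear sequence:** 10 steps (1 → 22); 3, 9 and 19 enter as purchased building blocks.

**Steps most likely to fail**

1. **Step 8.**
   - Possible failure modes are: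
     - methyl transfer to a peroxide oxygen, with O–O cleavage;
     - ionisation with loss of the ring peroxide instead of methoxide;
     - proton loss from the cation to a peroxy enol ether;
     - over-reaction at C3.
   - The fallback uses only known chemistry, sets out from 11 and comes back at 18.
   - Mukaiyama–Isayama hydroperoxysilylation of the 1,1-disubstituted alkene (Co(thd)2, O2, Et3SiH) should give the triethylsilyl peroxide F1 as both C6 epimers.
   - TEMPO/PhI(OAc)2 oxidation then leads to the aldehyde F2.
   - p-TsOH in methanol removes the silyl group, closes the peroxyhemiacetal and caps it as the methyl acetal.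
   - This gives 18 together with its C6 epimer F3, to be separated by chromatography. Stereocontrol at C6 is given up in exchange for precedent.

2. **Step 9.**
   - Facial selectivity at C3 may be insufficient, or ionisation may occur at the ring C3–O2 bond and open the ring.
   - The fallback sets out from 18 and comes back at 21 by C–O instead of C–C bond formation at C3.
   - Aqueous acid hydrolysis gives the peroxyhemiacetal F4.
   - A Horner–Wadsworth–Emmons reaction under Masamune–Roush conditions (trimethyl phosphonoacetate, LiCl, i-Pr2NEt) on its open form gives the hydroperoxy enoate F5.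
   - Amine-catalysed 6-exo oxa-Michael closure gives 21 beside its C3 epimer F6, to be separated.

3. **Step 7.**
   - The carbonyl oxide may be captured by the internal aldehyde to give a bicyclic ozonide.
   - The aldehyde may be over-oxidised.
   - Hydrogen peroxide may be lost by exchange with methanol during acetalisation.
   - The fallback sets out from 12 and comes back at 16, taking the O–O unit from hydrogen peroxide instead of ozone.
   - Reductive ozonolysis (O3, then Me2S) gives the keto aldehyde F7.
   - Urea–H2O2 with Sc(OTf)3 in methanol condenses with F7 to give the cyclic bis-peroxyacetal 16.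

**Further compounds**
F1 | step 8 | (2S,6R)-2,4,6-trimethyl-15-phenyl-4-[(triethylsilyl)peroxy]pentadecan-1-ol (both C4 epimers) | CC[Si](CC)(CC)OOC(C)(C[C@H](C)CO)C[C@H](C)CCCCCCCCCc1ccccc1
F2 | step 8 | (2S,6R)-2,4,6-trimethyl-15-phenyl-4-[(triethylsilyl)peroxy]pentadecanal (both C4 epimers) | CC[Si](CC)(CC)OOC(C)(C[C@H](C)C=O)C[C@H](C)CCCCCCCCCc1ccccc1
F3 | step 8 | (4S,6S)-3-methoxy-4,6-dimethyl-6-[(2R)-2-methyl-11-phenylundecyl]-1,2-dioxane | C[C@H](CCCCCCCCCc1ccccc1)C[C@@]1(C)C[C@H](C)C(OC)OO1
F4 | step 9 | (4S,6R)-4,6-dimethyl-6-[(2R)-2-methyl-11-phenylundecyl]-1,2-dioxan-3-ol | C[C@H](CCCCCCCCCc1ccccc1)C[C@]1(C)C[C@H](C)C(O)OO1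
F5 | step 9 | methyl (2E,4S,6R,8R)-6-hydroperoxy-4,6,8-trimethyl-17-phenylheptadec-2-enoate | C[C@H](CCCCCCCCCc1ccccc1)C[C@](OO)(C)C[C@H](C)/C=C/C(=O)OC
F6 | step 9 | methyl 2-[(3R,4S,6R)-4,6-dimethyl-6-[(2R)-2-methyl-11-phenylundecyl]-1,2-dioxan-3-yl]acetate | C[C@H](CCCCCCCCCc1ccccc1)C[C@]1(C)C[C@H](C)[C@@H](CC(=O)OC)OO1
F7 | step 7 | (2S,6R)-2,6-dimethyl-4-oxo-15-phenylpentadecanal | C[C@H](CCCCCCCCCc1ccccc1)CC(=O)C[C@H](C)C=O
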